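**Strategy.** The heterocycle of the lower flavan-3,4-diol unit (O1–C2–C3–C4–C4a–C8a) is disconnected at C4–C4a and O1–C2 into a phenol and one enantiopure cis-epoxy aldehyde carrying ring B. In the key step the magnesium phenoxide of the complete upper flavan, already joined through its C4 to the lower pyrogallol ring, attacks the aldehyde with its only free ortho carbon (C4a, ortho to O1, para to O7); O1 then opens the epoxide at the benzylic C2 with inversion. One flask forges two bonds, the last ring and the 2,3-cis-3,4-trans triad. The same annulation first builds the upper unit, whose C4 cation is captured by the next phenol.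

Key step: step 7

Remark: compounds 1, 4 and 5 are taken as commercial; the configuration at C4 of 10 is immaterial, because step 6 ionizes that centre.
Remark: the CIP descriptor of the upper C4 changes with the substitution of the lower ring (S in 11 and 14, R in 12 and 13), while its geometry (aryl trans to the C3 hydroxyl) stays the same.

**Step 1**
Reactants: 1 2,3-bis(benzyloxy)benzaldehyde
Product: 3 2,3-bis(benzyloxy)phenol, via aryl formate 2 (not isolated)
Conditions: mCPBA, CH2Cl2, rt; then K2CO3 (cat.), MeOH, rt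
Reagents that add atoms: 3-chloroperoxybenzoic acid (mCPBA), OOC(=O)c1cccc(Cl)c1
Why: Baeyer–Villiger (Dakin-type) oxidation of an electron-rich ortho-alkoxybenzaldehyde, in which the aryl group migrates to give the formate that is methanolysed to the phenol; benzyl ethers are inert.

**Step 2**
Reactants: 4 3,4-bis(benzyloxy)benzaldehyde; 5 ethyl 2-[bis(2,2,2-trifluoroethoxy)phosphoryl]acetate
Product: 6 ethyl (2Z)-3-[3,4-bis(benzyloxy)phenyl]prop-2-enoate
Conditions: KN(SiMe3)2, 18-crown-6, THF, −78 °C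
Reagents that add atoms: none
Why: Still–Gennari olefination, in which the electron-poor phosphonate under dissociating conditions collapses kinetically to the Z-enoate.

**Step 3**
Reactants: 6 ethyl (2Z)-3-[3,4-bis(benzyloxy)phenyl]prop-2-enoate
Product: 7 ethyl (2S,3S)-3-[3,4-bis(benzyloxy)phenyl]oxirane-2-carboxylate (cis-epoxide)
Conditions: (S,S)-(salen)MnCl (cat.; salen = N,N'-bis(3,5-di-tert-butylsalicylidene)cyclohexane-1,2-diamine dianion), 4-phenylpyridine N-oxide (cat.), aq. NaOCl (pH 11), CH2Cl2, 0 °C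
Reagents that add atoms: sodium hypochlorite, [Na+].[O-]Cl
Why: Jacobsen epoxidation of a cis-cinnamate ester; the (S,S) catalyst, mirror image of the one that gives (2R,3R)-glycidates from cis-cinnamates, should deliver oxygen to the face that gives the (2S,3S)-cis-epoxide, which fixes C2 and C3 of both flavan units, and any trans-epoxide from stepwise collapse is removed by chromatography.

**Step 4**
Reactants: 7 ethyl (2S,3S)-3-[3,4-bis(benzyloxy)phenyl]oxirane-2-carboxylate
Product: 8 (2S,3S)-3-[3,4-bis(benzyloxy)phenyl]oxirane-2-carbaldehyde (cis-epoxide)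
Conditions: i-Bu2AlH (1.1 equiv), CH2Cl2, −78 °C; MeOH, aq. potassium sodium tartrate
Reagents that add atoms: none
Why: Partial reduction of the ester through the tetrahedral aluminium hemiacetal, stable at −78 °C; no stereocentre is touched, and the aldehyde is used crude at once to avoid epimerization at its α-carbon.

**Step 5**
Reactants: 3 2,3-bis(benzyloxy)phenol; 8 (2S,3S)-3-[3,4-bis(benzyloxy)phenyl]oxirane-2-carbaldehyde
Product: 10 (2R,3R,4S)-7,8-bis(benzyloxy)-2-[3,4-bis(benzyloxy)phenyl]-3,4-dihydro-2H-chromene-3,4-diol, via epoxy carbinol 9 (not isolated)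
Conditions: n-Bu2Mg (0.5 equiv per 3), toluene–CH2Cl2, 0 °C; 8, −20 °C to rt; then Ti(OiPr)4 (1.5 equiv), rt
Reagents that add atoms: none
Why: The annulation of the key step run first on the simple phenol: ortho-specific hydroxyalkylation of the magnesium phenoxide by the aldehyde (only one ortho position is free), then 6-endo opening of the cis-epoxide at the benzylic carbon by the phenol oxygen with inversion, so that C2 and C3 come from 8 as the 2,3-cis pair.

**Step 6**
Reactants: 10 (2R,3R,4S)-7,8-bis(benzyloxy)-2-[3,4-bis(benzyloxy)phenyl]-3,4-dihydro-2H-chromene-3,4-diol; 3 2,3-bis(benzyloxy)phenol (4 equiv)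
Product: 11 (2R,3R,4S)-4-[2,3-bis(benzyloxy)-4-hydroxyphenyl]-7,8-bis(benzyloxy)-2-[3,4-bis(benzyloxy)phenyl]-3,4-dihydro-2H-chromen-3-ol
Conditions: TsOH·H2O (5 mol%), (CF3)2CHOH–CH2Cl2, 0 °C
Reagents that add atoms: none
Why: Friedel–Crafts alkylation: the C4 hydroxyl of 10 leaves as water to give the benzylic cation stabilized by O1 and O7, phenol 3 should attack through the position para to its free hydroxyl (favoured in the hydrogen-bonding fluoroalcohol) from the face trans to the C3 hydroxyl of the 2,3-cis cation, which sets C4 as 3,4-trans, and the excess of 3 suppresses self-condensation.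

**Step 7**
Reactants: 11 (2R,3R,4S)-4-[2,3-bis(benzyloxy)-4-hydroxyphenyl]-7,8-bis(benzyloxy)-2-[3,4-bis(benzyloxy)phenyl]-3,4-dihydro-2H-chromen-3-ol; 8 (2S,3S)-3-[3,4-bis(benzyloxy)phenyl]oxirane-2-carbaldehyde (1.5 equiv)
Product: 13 (2R,3R,4S)-7,8-bis(benzyloxy)-2-[3,4-bis(benzyloxy)phenyl]-6-{(2R,3R,4R)-7,8-bis(benzyloxy)-2-[3,4-bis(benzyloxy)phenyl]-3-hydroxy-3,4-dihydro-2H-chromen-4-yl}-3,4-dihydro-2H-chromene-3,4-diol (octa-O-benzyl ether of the target), via epoxy carbinol 12 (not isolated)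
Conditions: n-Bu2Mg (1.0 equiv), toluene–CH2Cl2, 0 °C; 8, −20 °C to rt; then Ti(OiPr)4 (1.5 equiv), rt
Reagents that add atoms: none
Why: The halide-free magnesium aryloxide of 11 binds the aldehyde of 8 and delivers its only free ortho carbon (future C4a, ortho to O1 and para to O7) through a six-membered metal-bridged transition state, the ortho-specific hydroxyalkylation of magnesium phenoxides by aldehydes known also for chiral α-oxygenated aldehydes; the epoxy alkoxide 12 is then closed by the likewise known Ti(OiPr)4-mediated opening of a 2,3-epoxy alcohol at its distal carbon, here with the neighbouring phenol oxygen as nucleophile. The ring closes in the 6-endo-tet mode at C2, which is benzylic to ring B and is the carbon that the titanium-bound epoxy alkoxide activates, so 5-exo attack at C3 should not compete. C3 is carried unchanged from 8, and C2 is set by backside attack of O1 on the cis-epoxide, which gives the 2,3-cis arrangement in the absolute sense fixed by the reagent and not by the remote upper unit. C4 is set in the C–C bond formation by a Cram-chelate arrangement in which magnesium bridges the aldehyde and epoxide oxygens and the aryl carbon enters from the face of the C3 hydrogen, away from C2 and ring B, giving the threo carbinol and hence the 3,4-trans diol. The step needs C- over O-alkylation at a single site (secured by the chelated phenoxide and by the benzyloxy group on the other ortho position), inversion and not ionization at C2 (secured by aprotic, weakly Lewis-acidic conditions and the intramolecular nucleophile) and an inert upper C3 alkoxide (no electrophile lies within its reach). The two events are known separately; running them in one flask on an epoxy aldehyde is the untested element, chosen because the intermediate epoxy phenol is expected to be too labile to isolate.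

**Step 8**
Reactants: 13 octa-O-benzyl ether of the target
Product: 14 (2R,3R,4S)-2-(3,4-dihydroxyphenyl)-6-[(2R,3R,4S)-2-(3,4-dihydroxyphenyl)-3,7,8-trihydroxy-3,4-dihydro-2H-chromen-4-yl]-3,4-dihydro-2H-chromene-3,4,7,8-tetrol
Conditions: H2 (1 atm), Pd(OH)2/C, THF–MeOH, rt, stopped when debenzylation is complete; argon work-up
Reagents that add atoms: none
Why: Hydrogenolysis of the eight aryl benzyl ethers, which should cleave much faster under neutral conditions than the secondary benzylic C4–OH and C2–O1 bonds, so that no stereocentre is touched.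

**Compound list**
1 | 2,3-bis(benzyloxy)benzaldehyde | O=Cc1cccc(OCc2ccccc2)c1OCc1ccccc1 | starting material
2 | 2,3-bis(benzyloxy)phenyl formate | O=COc1cccc(OCc2ccccc2)c1OCc1ccccc1 | intermediate (not isolated)
3 | 2,3-bis(benzyloxy)phenol | Oc1cccc(OCc2ccccc2)c1OCc1ccccc1 | intermediate
4 | 3,4-bis(benzyloxy)benzaldehyde | O=Cc1ccc(OCc2ccccc2)c(OCc2ccccc2)c1 | starting material
5 | ethyl 2-[bis(2,2,2-trifluoroethoxy)phosphoryl]acetate | CCOC(=O)CP(=O)(OCC(F)(F)F)OCC(F)(F)F | starting material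
6 | ethyl (2Z)-3-[3,4-bis(benzyloxy)phenyl]prop-2-enoate | CCOC(=O)/C=C\c1ccc(OCc2ccccc2)c(OCc2ccccc2)c1 | intermediate
7 | ethyl (2S,3S)-3-[3,4-bis(benzyloxy)phenyl]oxirane-2-carboxylate (cis) | CCOC(=O)[C@H]1O[C@H]1c1ccc(OCc2ccccc2)c(OCc2ccccc2)c1 | intermediate
8 | (2S,3S)-3-[3,4-bis(benzyloxy)phenyl]oxirane-2-carbaldehyde (cis) | O=C[C@H]1O[C@H]1c1ccc(OCc2ccccc2)c(OCc2ccccc2)c1 | intermediate
9 | (S)-[3,4-bis(benzyloxy)-2-hydroxyphenyl]{(2R,3S)-3-[3,4-bis(benzyloxy)phenyl]oxiran-2-yl}methanol (threo carbinol, cis-epoxide, present as its magnesium alkoxide) | Oc1c([C@H](O)[C@H]2O[C@H]2c2ccc(OCc3ccccc3)c(OCc3ccccc3)c2)ccc(OCc2ccccc2)c1OCc1ccccc1 | intermediate (not isolated)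
10 | (2R,3R,4S)-7,8-bis(benzyloxy)-2-[3,4-bis(benzyloxy)phenyl]-3,4-dihydro-2H-chromene-3,4-diol (2,3-cis-3,4-trans) | c1cc2c(c(OCc3ccccc3)c1OCc1ccccc1)O[C@H](c1ccc(OCc3ccccc3)c(OCc3ccccc3)c1)[C@H](O)[C@H]2O | intermediate
11 | (2R,3R,4S)-4-[2,3-bis(benzyloxy)-4-hydroxyphenyl]-7,8-bis(benzyloxy)-2-[3,4-bis(benzyloxy)phenyl]-3,4-dihydro-2H-chromen-3-ol (2,3-cis-3,4-trans) | O(Cc1ccccc1)c1ccc([C@H]2Oc3c(ccc(OCc4ccccc4)c3OCc3ccccc3)[C@H](c3ccc(O)c(OCc4ccccc4)c3OCc3ccccc3)[C@H]2O)cc1OCc1ccccc1 | intermediate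
12 | (2R,3R,4R)-4-{2,3-bis(benzyloxy)-4-hydroxy-5-[(S)-hydroxy{(2R,3S)-3-[3,4-bis(benzyloxy)phenyl]oxiran-2-yl}methyl]phenyl}-7,8-bis(benzyloxy)-2-[3,4-bis(benzyloxy)phenyl]-3,4-dihydro-2H-chromen-3-ol | O(Cc1ccccc1)c1ccc([C@H]2Oc3c(ccc(OCc4ccccc4)c3OCc3ccccc3)[C@H](c3cc([C@H](O)[C@H]4O[C@H]4c4ccc(OCc5ccccc5)c(OCc5ccccc5)c4)c(O)c(OCc4ccccc4)c3OCc3ccccc3)[C@H]2O)cc1OCc1ccccc1 | intermediate (not isolated)
13 | (2R,3R,4S)-7,8-bis(benzyloxy)-2-[3,4-bis(benzyloxy)phenyl]-6-{(2R,3R,4R)-7,8-bis(benzyloxy)-2-[3,4-bis(benzyloxy)phenyl]-3-hydroxy-3,4-dihydro-2H-chromen-4-yl}-3,4-dihydro-2H-chromene-3,4-diol | O(Cc1ccccc1)c1ccc([C@H]2Oc3c(ccc(OCc4ccccc4)c3OCc3ccccc3)[C@H](c3cc4c(c(OCc5ccccc5)c3OCc3ccccc3)O[C@H](c3ccc(OCc5ccccc5)c(OCc5ccccc5)c3)[C@H](O)[C@H]4O)[C@H]2O)cc1OCc1ccccc1 | intermediate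
14 | (2R,3R,4S)-2-(3,4-dihydroxyphenyl)-6-[(2R,3R,4S)-2-(3,4-dihydroxyphenyl)-3,7,8-trihydroxy-3,4-dihydro-2H-chromen-4-yl]-3,4-dihydro-2H-chromene-3,4,7,8-tetrol | Oc1ccc([C@H]2Oc3c(ccc(O)c3O)[C@H](c3cc4c(c(O)c3O)O[C@H](c3ccc(O)c(O)c3)[C@H](O)[C@H]4O)[C@H]2O)cc1O | target

**Count.** Total steps: 8. Longest linear sequence: 7 steps (4 → 6 → 7 → 8 → 10 → 11 → 13 → 14); step 1 is a one-step side branch.

**Steps most likely to fail**

Step 7. Three processes threaten it: C–C bond formation outside the magnesium chelate, which would erode facial selectivity at the aldehyde carbon; α-epimerization or rearrangement of the epoxy aldehyde on the Lewis-acidic metal before it is captured; and ionization at the benzylic epoxide carbon, which would cost the inversion at C2. The fallback sets out from 11 (and from 4 for the alkyne) and returns at 13. Ortho-formylation of 11 with MgCl2, Et3N and paraformaldehyde (MeCN, reflux) should give the salicylaldehyde (2R,3R,4R)-4-[2,3-bis(benzyloxy)-5-formyl-4-hydroxyphenyl]-7,8-bis(benzyloxy)-2-[3,4-bis(benzyloxy)phenyl]-3,4-dihydro-2H-chromen-3-ol F1. Ohira–Bestmann homologation of 4 (dimethyl (1-diazo-2-oxopropyl)phosphonate, K2CO3, MeOH) should give 1,2-bis(benzyloxy)-4-ethynylbenzene F2. Catalytic asymmetric alkynylation of F1 with F2 (Me2Zn in excess, ProPhenol ligand of the enantiomer that delivers the R carbinol, toluene) should give the (R)-propargylic alcohol F3. Semi-hydrogenation (H2, Pd/CaCO3 poisoned with Pb(OAc)2, quinoline, EtOAc) should give the (R,Z)-allylic alcohol F4. Epoxidation with mCPBA (NaHCO3, CH2Cl2, 0 °C) is threo-selective through A(1,3) strain and should give 12, which is closed to 13 with Ti(OiPr)4 as in the main route. In this sequence C4 comes from the catalyst, C2 and C3 are relayed from C4, and no epoxy aldehyde is handled; the final epoxide opening with inversion is kept.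

Step 5. The magnesium bis(aryloxide) may add to the aldehyde too slowly, so that 8 is lost to epimerization or self-condensation before the ring is built. The fallback sets out from 3 and returns at 10. Amine-catalysed ortho-bromination (N-bromosuccinimide, i-Pr2NH cat., CH2Cl2, 0 °C) should give 2,3-bis(benzyloxy)-6-bromophenol F5. Two equivalents of n-BuLi (THF, −78 °C) generate the O,C-dilithio species, a pre-formed aryl nucleophile that adds to 8 at −78 °C; Ti(OiPr)4 at rt then closes the ring to 10. If facial control at the aldehyde is lost, the (R)-carbinol epimer of 9, (R)-[3,4-bis(benzyloxy)-2-hydroxyphenyl]{(2R,3S)-3-[3,4-bis(benzyloxy)phenyl]oxiran-2-yl}methanol F6 (present only in the flask), forms alongside and leads to the C4 epimer of 10, (2R,3R,4R)-7,8-bis(benzyloxy)-2-[3,4-bis(benzyloxy)phenyl]-3,4-dihydro-2H-chromene-3,4-diol F7, which gives the same cation in step 6.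

Step 6. The cation may attack ortho instead of para to the phenolic hydroxyl (poor regioselectivity), and the product phenol may be alkylated a second time. The fallback sets out from 3 and 10 and returns at 11. Silylation of 3 (i-Pr3SiCl, imidazole, DMF) should give [2,3-bis(benzyloxy)phenoxy]tri(propan-2-yl)silane F8, in which the bulky silyl group, pushed towards the ortho C–H by the neighbouring benzyloxy group, shields that site. Friedel–Crafts alkylation with 10 (BF3·OEt2, CH2Cl2, −40 °C) should then occur only para to the silyloxy group and give the silyl ether of 11, (2R,3R,4S)-4-{2,3-bis(benzyloxy)-4-[tri(propan-2-yl)silyloxy]phenyl}-7,8-bis(benzyloxy)-2-[3,4-bis(benzyloxy)phenyl]-3,4-dihydro-2H-chromen-3-ol F9. Bu4NF (THF, 0 °C) frees the phenol 11.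

**Further compounds**
F1 | step 7 | (2R,3R,4R)-4-[2,3-bis(benzyloxy)-5-formyl-4-hydroxyphenyl]-7,8-bis(benzyloxy)-2-[3,4-bis(benzyloxy)phenyl]-3,4-dihydro-2H-chromen-3-ol | O(Cc1ccccc1)c1ccc([C@H]2Oc3c(ccc(OCc4ccccc4)c3OCc3ccccc3)[C@H](c3cc(C=O)c(O)c(OCc4ccccc4)c3OCc3ccccc3)[C@H]2O)cc1OCc1ccccc1
F2 | step 7 | 1,2-bis(benzyloxy)-4-ethynylbenzene | C#Cc1ccc(OCc2ccccc2)c(OCc2ccccc2)c1
F3 | step 7 | (2R,3R,4R)-4-{2,3-bis(benzyloxy)-5-[(1R)-3-[3,4-bis(benzyloxy)phenyl]-1-hydroxyprop-2-yn-1-yl]-4-hydroxyphenyl}-7,8-bis(benzyloxy)-2-[3,4-bis(benzyloxy)phenyl]-3,4-dihydro-2H-chromen-3-ol | O(Cc1ccccc1)c1ccc([C@H]2Oc3c(ccc(OCc4ccccc4)c3OCc3ccccc3)[C@H](c3cc([C@H](O)C#Cc4ccc(OCc5ccccc5)c(OCc5ccccc5)c4)c(O)c(OCc4ccccc4)c3OCc3ccccc3)[C@H]2O)cc1OCc1ccccc1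
F4 | step 7 | (2R,3R,4R)-4-{2,3-bis(benzyloxy)-5-[(1R,2Z)-3-[3,4-bis(benzyloxy)phenyl]-1-hydroxyprop-2-en-1-yl]-4-hydroxyphenyl}-7,8-bis(benzyloxy)-2-[3,4-bis(benzyloxy)phenyl]-3,4-dihydro-2H-chromen-3-ol | O(Cc1ccccc1)c1ccc([C@H]2Oc3c(ccc(OCc4ccccc4)c3OCc3ccccc3)[C@H](c3cc([C@H](O)/C=C\c4ccc(OCc5ccccc5)c(OCc5ccccc5)c4)c(O)c(OCc4ccccc4)c3OCc3ccccc3)[C@H]2O)cc1OCc1ccccc1
F5 | step 5 | 2,3-bis(benzyloxy)-6-bromophenol | Oc1c(Br)ccc(OCc2ccccc2)c1OCc1ccccc1
F6 | step 5 | (R)-[3,4-bis(benzyloxy)-2-hydroxyphenyl]{(2R,3S)-3-[3,4-bis(benzyloxy)phenyl]oxiran-2-yl}methanol | Oc1c([C@@H](O)[C@H]2O[C@H]2c2ccc(OCc3ccccc3)c(OCc3ccccc3)c2)ccc(OCc2ccccc2)c1OCc1ccccc1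
F7 | step 5 | (2R,3R,4R)-7,8-bis(benzyloxy)-2-[3,4-bis(benzyloxy)phenyl]-3,4-dihydro-2H-chromene-3,4-diol | c1cc2c(c(OCc3ccccc3)c1OCc1ccccc1)O[C@H](c1ccc(OCc3ccccc3)c(OCc3ccccc3)c1)[C@H](O)[C@@H]2O
F8 | step 6 | [2,3-bis(benzyloxy)phenoxy]tri(propan-2-yl)silane | CC(C)[Si](Oc1cccc(OCc2ccccc2)c1OCc1ccccc1)(C(C)C)C(C)C
F9 | step 6 | (2R,3R,4S)-4-{2,3-bis(benzyloxy)-4-[tri(propan-2-yl)silyloxy]phenyl}-7,8-bis(benzyloxy)-2-[3,4-bis(benzyloxy)phenyl]-3,4-dihydro-2H-chromen-3-ol | O(Cc1ccccc1)c1ccc([C@H]2Oc3c(ccc(OCc4ccccc4)c3OCc3ccccc3)[C@H](c3ccc(O[Si](C(C)C)(C(C)C)C(C)C)c(OCc4ccccc4)c3OCc3ccccc3)[C@H]2O)cc1OCc1ccccc1
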